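**Retrosynthetic overview**

- The strategy rests on how the twelve quinone carbons divide. In each ring the four contiguous carbons C(=O)–C(CH3)=C(OH)–C(=O) are one squarate-derived four-membered ring. The other two carbons of both rings (the arylethyl-bearing carbon and the ring-junction carbon of each) together are one buta-1,3-diene, ArCH2CH2–C=CH–CH=C–CH2CH2Ph, whose central bond is the quinone–quinone bond.
- Hydroxyquinone ⇐ isopropoxyquinone (hydrolysis) ⇐ bis-hydroquinone (oxidation) ⇐ diene-linked bis(4-hydroxycyclobutenone), by a double thermal ring expansion that closes both six-membered carbocycles.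
- Bis(cyclobutenone) ⇐ 1,4-dilithiodiene + two 3-isopropoxy-4-methylcyclobutenediones; dianion ⇐ 2,5-disubstituted tellurophene ⇐ unsymmetrical 1,3-diyne ⇐ Cadiot–Chodkiewicz coupling of two arylbutynes.
- Ring order: the tellurophene (temporary, opened again), the two four-membered rings (from squarate), then both quinone rings in one operation.

Key step: step 9

Assumption: the target carries no descriptor for the quinone–quinone axis, so no axial control is attempted and any axially chiral intermediate is taken as racemic.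

**Step 1**
Reactants: 1 2-methoxybenzyl chloride; 2 1-(trimethylsilyl)propyne
Product: 4 4-(2-methoxyphenyl)-1-(trimethylsilyl)but-1-yne, via 3-(trimethylsilyl)prop-2-yn-1-yllithium 3 (not isolated)
Conditions: n-BuLi, THF, −78 → −20 °C; then 1, −78 °C → rt
Reagents that add atoms: none
Why: Propargylic lithiation of the silyl-capped propyne followed by SN2 alkylation with the benzylic chloride should give the propargylic product, because the silyl group blocks the alkyne terminus and disfavours the allenyl isomer.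

**Step 2**
Reactants: 4 4-(2-methoxyphenyl)-1-(trimethylsilyl)but-1-yne
Product: 5 4-(2-methoxyphenyl)but-1-yne
Conditions: K2CO3, MeOH, rt
Reagents that add atoms: none
Why: Base-mediated protodesilylation (methanolysis of the C(sp)–Si bond) frees the terminal alkyne and does not touch the aryl methyl ether.

**Step 3**
Reactants: 6 4-phenylbut-1-yne
Product: 7 1-bromo-4-phenylbut-1-yne
Conditions: NBS, AgNO3 (cat.), acetone, rt
Reagents that add atoms: N-bromosuccinimide, O=C1CCC(=O)N1Br
Why: Silver-catalysed electrophilic bromination of a terminal alkyne through the silver acetylide is the standard route to 1-bromoalkynes.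

**Step 4**
Reactants: 5 4-(2-methoxyphenyl)but-1-yne; 7 1-bromo-4-phenylbut-1-yne
Product: 8 1-methoxy-2-(8-phenylocta-3,5-diyn-1-yl)benzene
Conditions: CuCl (5 mol %), NH2OH·HCl, 30% aq. n-BuNH2, Et2O, 0 °C → rt
Reagents that add atoms: none
Why: Cadiot–Chodkiewicz coupling of the copper acetylide of 5 with bromoalkyne 7 gives the unsymmetrical diyne, with hydroxylamine keeping copper monovalent so that Glaser homocoupling is held back.

**Step 5**
Reactants: 8 1-methoxy-2-(8-phenylocta-3,5-diyn-1-yl)benzene
Product: 9 2-[2-(2-methoxyphenyl)ethyl]-5-(2-phenylethyl)tellurophene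
Conditions: Te, NaBH4, H2O/EtOH, 80 °C (forms Na2Te); then 8, THF/EtOH, rt → 50 °C
Reagents that add atoms: sodium telluride (made in the flask from Te and NaBH4), [Na+].[Na+].[Te-2]
Why: Telluride adds to one alkyne and the resulting alkenyl tellurolate closes onto the second alkyne (hydrotelluration then 5-endo cyclisation), the established tellurophene synthesis from 1,3-diynes.

**Step 6**
Reactants: 10 diisopropyl squarate
Product: 11 4-hydroxy-2,3-diisopropoxy-4-methylcyclobut-2-en-1-one
Conditions: MeLi, THF, −78 °C; aq. NH4Cl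
Reagents that add atoms: methyllithium, [Li]C
Why: 1,2-addition of methyllithium to one of the two equivalent squarate carbonyls stops at monoaddition at low temperature, and the racemic carbinol centre is removed in the next step.

**Step 7**
Reactants: 11 4-hydroxy-2,3-diisopropoxy-4-methylcyclobut-2-en-1-one
Product: 12 3-isopropoxy-4-methylcyclobut-3-ene-1,2-dione
Conditions: conc. HCl (cat.), CH2Cl2, rt
Reagents that add atoms: none
Why: Acid-catalysed allylic transposition of the tertiary hydroxyl through the alkoxy-stabilised cyclobutenyl cation, with loss of isopropanol, is the standard squarate-to-cyclobutenedione rearrangement.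

**Step 8**
Reactants: 9 2-[2-(2-methoxyphenyl)ethyl]-5-(2-phenylethyl)tellurophene; 12 3-isopropoxy-4-methylcyclobut-3-ene-1,2-dione (2.5 equiv)
Product: 14 4,4'-[(3Z,5Z)-1-(2-methoxyphenyl)-8-phenylocta-3,5-diene-3,6-diyl]bis(4-hydroxy-3-isopropoxy-2-methylcyclobut-2-en-1-one), via (3E,5E)-3,6-dilithio-1-(2-methoxyphenyl)-8-phenylocta-3,5-diene 13 (not isolated)
Conditions: n-BuLi (2.1 equiv), THF, −78 °C; then cannula transfer into 12, THF, −78 °C; aq. NH4Cl at −78 °C
Reagents that add atoms: none
Why: Double tellurium–lithium exchange opens the tellurophene with retention at both alkenyl carbons, and each alkenyllithium adds 1,2 to the C2 ketone of 12 (C1 is deactivated as a vinylogous ester), the two carbinol centres forming as an uncontrolled mixture that step 9 destroys.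

**Step 9**
Reactants: 14 4,4'-[(3Z,5Z)-1-(2-methoxyphenyl)-8-phenylocta-3,5-diene-3,6-diyl]bis(4-hydroxy-3-isopropoxy-2-methylcyclobut-2-en-1-one)
Product: 15 4,4'-diisopropoxy-6-[2-(2-methoxyphenyl)ethyl]-3,3'-dimethyl-6'-(2-phenylethyl)biphenyl-2,2',5,5'-tetrol
Conditions: degassed toluene (dilute), 110 °C, Ar (p-xylene, 138 °C if slow)
Reagents that add atoms: none
Why: Proposed new method: each 4-hydroxycyclobutenone should open by thermal 4π conrotation with the hydroxyl turning outward, which places the alkenyl arm next to the ketene, and the dienylketene should then close by 6π electrocyclisation between the ketene carbon and the CH carbon of its own alkene, after which enolisation aromatises the ring. The closest known reaction is the Moore ring expansion of a single 4-alkenyl-4-hydroxycyclobutenone to a hydroquinone, and what is new is that two such units sit on the termini of one diene and react in turn, so that the former central diene bond becomes the biaryl bond without any coupling of hindered arenes. Both six-membered carbocycles are closed in the same mode, a disrotatory 6π closure forming the bond from the former cyclobutenone carbonyl carbon to a diene CH carbon, the second one on an aryl-substituted alkene once the first ring is aromatic. No stereocentre remains, since the carbinol centres and the alkene geometry are erased on aromatisation and the tetra-ortho-substituted axis forms without control. The selectivity needed is 6π closure onto the inner CH carbon in preference to 8π closure onto the far diene terminus or capture of the ketene by a hydroxyl group. It should be secured because the far terminus is fully substituted and holds its quaternary ring carbon on the inward face, while the inner carbon bears hydrogen and only the 6π product aromatises irreversibly.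

**Step 10**
Reactants: 15 4,4'-diisopropoxy-6-[2-(2-methoxyphenyl)ethyl]-3,3'-dimethyl-6'-(2-phenylethyl)biphenyl-2,2',5,5'-tetrol
Product: 16 4,4'-diisopropoxy-2-[2-(2-methoxyphenyl)ethyl]-5,5'-dimethyl-2'-(2-phenylethyl)-[1,1'-bi(cyclohexa-1,4-diene)]-3,3',6,6'-tetrone
Conditions: Ag2O (excess), MgSO4, Et2O, rt
Reagents that add atoms: none
Why: Two-electron oxidation of each para-hydroquinone to the para-quinone by Ag2O is fast and leaves the aryl and enol ethers untouched.

**Step 11**
Reactants: 16 4,4'-diisopropoxy-2-[2-(2-methoxyphenyl)ethyl]-5,5'-dimethyl-2'-(2-phenylethyl)-[1,1'-bi(cyclohexa-1,4-diene)]-3,3',6,6'-tetrone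
Product: 17 4,4'-dihydroxy-2-[2-(2-methoxyphenyl)ethyl]-5,5'-dimethyl-2'-(2-phenylethyl)-[1,1'-bi(cyclohexa-1,4-diene)]-3,3',6,6'-tetrone (CNP0202346.0)
Conditions: 1 M aq. NaOH, THF/MeOH, 0 °C → rt, Ar; then 1 M HCl
Reagents that add atoms: sodium hydroxide (hydroxide oxygen), [Na+].[OH-]
Why: Each 2-isopropoxyquinone is a vinylogous ester and should undergo addition–elimination with hydroxide at the alkoxy-bearing carbon to give the hydroxyquinone anion, protonated on acidification, while the unactivated anisole methyl ether survives.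

**Compound list**

1 | 2-methoxybenzyl chloride | COc1ccccc1CCl | starting material
2 | 1-(trimethylsilyl)propyne | CC#C[Si](C)(C)C | starting material
3 | 3-(trimethylsilyl)prop-2-yn-1-yllithium | [Li]CC#C[Si](C)(C)C | intermediate
4 | 4-(2-methoxyphenyl)-1-(trimethylsilyl)but-1-yne | COc1ccccc1CCC#C[Si](C)(C)C | intermediate
5 | 4-(2-methoxyphenyl)but-1-yne | COc1ccccc1CCC#C | intermediate
6 | 4-phenylbut-1-yne | C#CCCc1ccccc1 | starting material
7 | 1-bromo-4-phenylbut-1-yne | BrC#CCCc1ccccc1 | intermediate
8 | 1-methoxy-2-(8-phenylocta-3,5-diyn-1-yl)benzene | COc1ccccc1CCC#CC#CCCc1ccccc1 | intermediate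
9 | 2-[2-(2-methoxyphenyl)ethyl]-5-(2-phenylethyl)tellurophene | COc1ccccc1CCC1=CC=C(CCc2ccccc2)[Te]1 | intermediate
10 | diisopropyl squarate | CC(C)OC1=C(OC(C)C)C(=O)C1=O | starting material
11 | 4-hydroxy-2,3-diisopropoxy-4-methylcyclobut-2-en-1-one (racemic) | CC(C)OC1=C(OC(C)C)C(C)(O)C1=O | intermediate
12 | 3-isopropoxy-4-methylcyclobut-3-ene-1,2-dione | CC1=C(OC(C)C)C(=O)C1=O | intermediate
13 | (3E,5E)-3,6-dilithio-1-(2-methoxyphenyl)-8-phenylocta-3,5-diene (each lithium cis to the central C4–C5 bond; E because carbon outranks lithium) | [Li]/C(CCc1ccccc1OC)=C\C=C(/[Li])CCc1ccccc1 | intermediate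
14 | 4,4'-[(3Z,5Z)-1-(2-methoxyphenyl)-8-phenylocta-3,5-diene-3,6-diyl]bis(4-hydroxy-3-isopropoxy-2-methylcyclobut-2-en-1-one), carbinol centres as a mixture | CC1=C(OC(C)C)C(O)(C1=O)/C(CCc1ccccc1OC)=C\C=C(/C1(O)C(OC(C)C)=C(C)C1=O)CCc1ccccc1 | intermediate
15 | 4,4'-diisopropoxy-6-[2-(2-methoxyphenyl)ethyl]-3,3'-dimethyl-6'-(2-phenylethyl)biphenyl-2,2',5,5'-tetrol | COc1ccccc1CCc1c(O)c(OC(C)C)c(C)c(O)c1-c1c(O)c(C)c(OC(C)C)c(O)c1CCc1ccccc1 | intermediate
16 | 4,4'-diisopropoxy-2-[2-(2-methoxyphenyl)ethyl]-5,5'-dimethyl-2'-(2-phenylethyl)-[1,1'-bi(cyclohexa-1,4-diene)]-3,3',6,6'-tetrone | COc1ccccc1CCC1=C(C2=C(CCc3ccccc3)C(=O)C(OC(C)C)=C(C)C2=O)C(=O)C(C)=C(OC(C)C)C1=O | intermediate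
17 | 4,4'-dihydroxy-2-[2-(2-methoxyphenyl)ethyl]-5,5'-dimethyl-2'-(2-phenylethyl)-[1,1'-bi(cyclohexa-1,4-diene)]-3,3',6,6'-tetrone (CNP0202346.0) | COc1ccccc1CCC1=C(C2=C(CCc3ccccc3)C(=O)C(O)=C(C)C2=O)C(=O)C(C)=C(O)C1=O | target

**Step count**

Total steps: 11. Longest linear sequence: 8 steps (1, 2, 4, 5, 8, 9, 10, 11).

**Steps most likely to fail**

Step 9 (double ring expansion). The inward-pointing diene arm may slow the 6π closure, so that 8π closure, capture of the ketene by a hydroxyl group (furanone formation) or ketene oligomerisation takes over. The second ring may also fail to close on the crowded aryl-substituted alkene.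

The fallback uses known reactions only, sets out from 1 and 12 and comes back at 16. Each ring is made alone by the ordinary single ring expansion and the ring–ring bond is made afterwards by cross-coupling.
- Chloride 1 and Mg give 2-methoxybenzylmagnesium chloride F1, which with 2,3-dibromopropene gives 2-bromo-4-(2-methoxyphenyl)but-1-ene F2. Bought benzylmagnesium chloride gives 2-bromo-4-phenylbut-1-ene F3 in the same way.
- Bromine–lithium exchange (t-BuLi, THF, −78 °C) gives [4-(2-methoxyphenyl)but-1-en-2-yl]lithium F4 and (4-phenylbut-1-en-2-yl)lithium F5.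
- Addition of each to the C2 ketone of 12 gives 4-hydroxy-3-isopropoxy-4-[4-(2-methoxyphenyl)but-1-en-2-yl]-2-methylcyclobut-2-en-1-one F6 and 4-hydroxy-3-isopropoxy-2-methyl-4-(4-phenylbut-1-en-2-yl)cyclobut-2-en-1-one F7.
- Heating each in toluene should give 3-isopropoxy-5-[2-(2-methoxyphenyl)ethyl]-2-methylbenzene-1,4-diol F8 and 3-isopropoxy-2-methyl-5-(2-phenylethyl)benzene-1,4-diol F9. The terminal CH2 of the alkene becomes the one unsubstituted ring carbon.
- Methylation (MeI, K2CO3, acetone) gives 3-isopropoxy-1,4-dimethoxy-5-[2-(2-methoxyphenyl)ethyl]-2-methylbenzene F10 and 3-isopropoxy-1,4-dimethoxy-2-methyl-5-(2-phenylethyl)benzene F11.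
- NBS in MeCN at 0 °C brominates the remaining ring position to 1-bromo-4-isopropoxy-2,5-dimethoxy-6-[2-(2-methoxyphenyl)ethyl]-3-methylbenzene F12 and 1-bromo-4-isopropoxy-2,5-dimethoxy-3-methyl-6-(2-phenylethyl)benzene F13. For F10 the trioxygenated ring should react ahead of the anisole ring with one equivalent.
- F13 with n-BuLi gives [4-isopropoxy-2,5-dimethoxy-3-methyl-6-(2-phenylethyl)phenyl]lithium F14, trapped with 2-isopropoxy-4,4,5,5-tetramethyl-1,3,2-dioxaborolane as 2-[4-isopropoxy-2,5-dimethoxy-3-methyl-6-(2-phenylethyl)phenyl]-4,4,5,5-tetramethyl-1,3,2-dioxaborolane F15.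
- Suzuki–Miyaura coupling of F12 with F15 (Pd(OAc)2, SPhos, K3PO4, toluene/H2O, 100 °C) gives 4,4'-diisopropoxy-2,2',5,5'-tetramethoxy-6-[2-(2-methoxyphenyl)ethyl]-3,3'-dimethyl-6'-(2-phenylethyl)biphenyl F16.
- Oxidative demethylation with (NH4)2Ce(NO3)6 in MeCN/H2O converts both para-dimethoxy rings into quinones and gives 16.

Step 8 (double exchange and double addition). After the first addition the remaining alkenyllithium may attack the four-membered ring already attached, at its vinylogous ester carbonyl or in conjugate fashion, instead of a second molecule of 12. Butyl species may also compete for 12 if the second exchange lags.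

The fallback sets out from 9 and comes back at 14. Dianion 13 is generated as in step 8 but quenched with I2 to give (3Z,5Z)-3,6-diiodo-1-(2-methoxyphenyl)-8-phenylocta-3,5-diene F17, which is purified free of tellurium compounds. Iodine–lithium exchange (t-BuLi, Et2O, −78 °C) returns 13, and MgBr2·OEt2 converts it into [(3Z,5Z)-1-(2-methoxyphenyl)-8-phenylocta-3,5-diene-3,6-diyl]bis(magnesium bromide) F18. Its softer carbon–magnesium bonds should add to the ketone of 12 at −78 °C and leave the vinylogous ester of the first-formed adduct alone. NH4Cl work-up gives 14.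

Step 11 (hydrolysis on the biquinone). Hydroxide may degrade the electron-poor biquinone, by conjugate addition at other ring carbons, ring contraction or oligomerisation, faster than it displaces the hindered isopropoxy groups.

The fallback sets out from 15 and comes back at 17, removing the isopropyl groups before the oxidation. BCl3 in CH2Cl2 (−78 → 0 °C) should cleave the two aryl isopropyl ethers of 15 selectively over the aryl methyl ether and give 6-[2-(2-methoxyphenyl)ethyl]-3,3'-dimethyl-6'-(2-phenylethyl)biphenyl-2,2',4,4',5,5'-hexol F19. Oxidation (Ag2O, or air in buffered MeOH) then takes each 1,2,4-trihydroxybenzene ring directly to the 2-hydroxy-1,4-quinone, which is 17.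

**Further compounds**

F1 | step 9 | 2-methoxybenzylmagnesium chloride | COc1ccccc1C[Mg]Cl
F2 | step 9 | 2-bromo-4-(2-methoxyphenyl)but-1-ene | COc1ccccc1CCC(Br)=C
F3 | step 9 | 2-bromo-4-phenylbut-1-ene | BrC(=C)CCc1ccccc1
F4 | step 9 | [4-(2-methoxyphenyl)but-1-en-2-yl]lithium | [Li]C(=C)CCc1ccccc1OC
F5 | step 9 | (4-phenylbut-1-en-2-yl)lithium | [Li]C(=C)CCc1ccccc1
F6 | step 9 | 4-hydroxy-3-isopropoxy-4-[4-(2-methoxyphenyl)but-1-en-2-yl]-2-methylcyclobut-2-en-1-one | CC1=C(OC(C)C)C(O)(C(=C)CCc2ccccc2OC)C1=O
F7 | step 9 | 4-hydroxy-3-isopropoxy-2-methyl-4-(4-phenylbut-1-en-2-yl)cyclobut-2-en-1-one | CC1=C(OC(C)C)C(O)(C(=C)CCc2ccccc2)C1=O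
F8 | step 9 | 3-isopropoxy-5-[2-(2-methoxyphenyl)ethyl]-2-methylbenzene-1,4-diol | Cc1c(O)cc(CCc2ccccc2OC)c(O)c1OC(C)C
F9 | step 9 | 3-isopropoxy-2-methyl-5-(2-phenylethyl)benzene-1,4-diol | Cc1c(O)cc(CCc2ccccc2)c(O)c1OC(C)C
F10 | step 9 | 3-isopropoxy-1,4-dimethoxy-5-[2-(2-methoxyphenyl)ethyl]-2-methylbenzene | Cc1c(OC)cc(CCc2ccccc2OC)c(OC)c1OC(C)C
F11 | step 9 | 3-isopropoxy-1,4-dimethoxy-2-methyl-5-(2-phenylethyl)benzene | Cc1c(OC)cc(CCc2ccccc2)c(OC)c1OC(C)C
F12 | step 9 | 1-bromo-4-isopropoxy-2,5-dimethoxy-6-[2-(2-methoxyphenyl)ethyl]-3-methylbenzene | Cc1c(OC)c(Br)c(CCc2ccccc2OC)c(OC)c1OC(C)C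
F13 | step 9 | 1-bromo-4-isopropoxy-2,5-dimethoxy-3-methyl-6-(2-phenylethyl)benzene | Cc1c(OC)c(Br)c(CCc2ccccc2)c(OC)c1OC(C)C
F14 | step 9 | [4-isopropoxy-2,5-dimethoxy-3-methyl-6-(2-phenylethyl)phenyl]lithium | Cc1c(OC)c([Li])c(CCc2ccccc2)c(OC)c1OC(C)C
F15 | step 9 | 2-[4-isopropoxy-2,5-dimethoxy-3-methyl-6-(2-phenylethyl)phenyl]-4,4,5,5-tetramethyl-1,3,2-dioxaborolane | Cc1c(OC)c(B2OC(C)(C)C(C)(C)O2)c(CCc3ccccc3)c(OC)c1OC(C)C
F16 | step 9 | 4,4'-diisopropoxy-2,2',5,5'-tetramethoxy-6-[2-(2-methoxyphenyl)ethyl]-3,3'-dimethyl-6'-(2-phenylethyl)biphenyl | COc1ccccc1CCc1c(OC)c(OC(C)C)c(C)c(OC)c1-c1c(OC)c(C)c(OC(C)C)c(OC)c1CCc1ccccc1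
F17 | step 8 | (3Z,5Z)-3,6-diiodo-1-(2-methoxyphenyl)-8-phenylocta-3,5-diene | I/C(CCc1ccccc1OC)=C\C=C(/I)CCc1ccccc1
F18 | step 8 | [(3Z,5Z)-1-(2-methoxyphenyl)-8-phenylocta-3,5-diene-3,6-diyl]bis(magnesium bromide) | Br[Mg]/C(CCc1ccccc1OC)=C\C=C(/[Mg]Br)CCc1ccccc1
F19 | step 11 | 6-[2-(2-methoxyphenyl)ethyl]-3,3'-dimethyl-6'-(2-phenylethyl)biphenyl-2,2',4,4',5,5'-hexol | COc1ccccc1CCc1c(O)c(O)c(C)c(O)c1-c1c(O)c(C)c(O)c(O)c1CCc1ccccc1
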